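Each acyl chain is cut at the C14–C15 single bond between the two Z-alkenes of its terminal (13Z,15Z)-diene. Because the chains on glycerol O1 and O2 are identical, one two-fold, geometry-retaining copper-mediated alkenyl–alkenyl coupling installs both fragile dienes in the last operation, leaving the C8–C9 oxirane rings, the 4,6-diynes, the esters and the free O3 hydroxyl untouched. The precursor is the 1,2-diacyl-sn-glycerol whose chains end in (13Z)-14-iodoalkenes and already hold the trans-(8S,9S)-oxiranes and the diynes; it is assembled by a two-fold Cadiot–Chodkiewicz coupling of a Sharpless-derived ethynyl oxirane with a bis(5-bromopent-4-ynoyl) glycerol.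

Key step: step 16

Remark on configuration: the glycerol carbon is S with the free hydroxyl on sn-C3, so the target is a 1,2-diacyl-sn-glycerol and (S)-solketal, whose free hydroxyl becomes O3, is the correct antipode; both oxiranes are trans-(8S,9S), which calls for L-(+)-tartrate in the epoxidation.

Remark on design: the diyne is made on glycerol esters and not on a free pent-4-ynoic acid, since a copper-bound 4-ynoate can cyclise to an enol lactone. The (Z)-iodoalkene is made by diimide reduction of an iodoalkyne, so that no E isomer is carried into two chains.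

**Chain fragment**

Step 1
Reactants: 1 hex-5-yn-1-ol
Product: 2 6-iodohex-5-yn-1-ol
Conditions: N-iodosuccinimide (1.15 equiv), AgNO3 (10 mol %), acetone, rt, dark
Reagents that add atoms: N-iodosuccinimide, O=C1CCC(=O)N1I
Why: Silver-catalysed electrophilic iodination of the terminal alkyne through its silver acetylide is fast and leaves the primary alcohol untouched.

Step 2
Reactants: 2 6-iodohex-5-yn-1-ol
Product: 3 (Z)-6-iodohex-5-en-1-ol
Conditions: 2-nitrobenzenesulfonylhydrazide (2 equiv), Et3N, THF/i-PrOH, rt, dark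
Reagents that add atoms: none
Why: Diimide reduction, in which diimide released from the sulfonylhydrazide transfers two hydrogens to the iodoalkyne in a concerted syn fashion, so only the (Z)-iodoalkene can form and the less reactive alkene should not be reduced further.

Step 3
Reactants: 3 (Z)-6-iodohex-5-en-1-ol
Product: 5 ethyl (2E,7Z)-8-iodoocta-2,7-dienoate, via (Z)-6-iodohex-5-enal 4 (not isolated)
Conditions: TEMPO (10 mol %), PhI(OAc)2 (1.1 equiv), CH2Cl2, rt; then Ph3P=CHCO2Et (1.6 equiv), rt
Reagents that add atoms: ethyl (triphenylphosphoranylidene)acetate, CCOC(=O)C=P(c1ccccc1)(c1ccccc1)c1ccccc1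
Why: Oxoammonium oxidation gives the aldehyde, which is trapped in the same flask by a Wittig reaction with the stabilised ylide, whose reversible addition favours the (E)-enoate; the iodoalkene is inert to both reagents.

Step 4
Reactants: 5 ethyl (2E,7Z)-8-iodoocta-2,7-dienoate
Product: 6 (2E,7Z)-8-iodoocta-2,7-dien-1-ol
Conditions: i-Bu2AlH (2.3 equiv), CH2Cl2, −78 °C; aq. KNaC4H4O6 work-up
Reagents that add atoms: none
Why: 1,2-Reduction of the conjugated ester by the aluminium hydride at −78 °C gives the allylic alcohol without touching the alkenyl iodide.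

Step 5
Reactants: 6 (2E,7Z)-8-iodoocta-2,7-dien-1-ol
Product: 7 [(2S,3S)-3-[(4Z)-5-iodopent-4-en-1-yl]oxiran-2-yl]methanol
Conditions: Ti(OiPr)4 (10 mol %), L-(+)-diethyl tartrate (12 mol %), t-BuOOH (2 equiv, isooctane), 4 Å MS, CH2Cl2, −20 °C
Reagents that add atoms: tert-butyl hydroperoxide, CC(C)(C)OO
Why: Katsuki–Sharpless asymmetric epoxidation, in which the titanium–L-(+)-tartrate complex binds the allylic hydroxyl and delivers the peroxide oxygen to the enantioface that gives the (2S,3S)-epoxide from an (E)-2-alken-1-ol (both oxirane stereocentres set here, trans by stereospecific syn addition), while the non-allylic, electron-poor iodoalkene is not epoxidised.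

Step 6
Reactants: 7 [(2S,3S)-3-[(4Z)-5-iodopent-4-en-1-yl]oxiran-2-yl]methanol
Product: 8 (2R,3S)-3-[(4Z)-5-iodopent-4-en-1-yl]oxirane-2-carbaldehyde
Conditions: TEMPO (10 mol %), PhI(OAc)2 (1.2 equiv), CH2Cl2, rt; short silica plug, used at once
Reagents that add atoms: none
Why: Non-basic oxoammonium oxidation of the primary alcohol stops at the aldehyde and cannot epimerise the oxirane carbon; the descriptor at C2 becomes R only because the formyl group now outranks C3.

Step 7
Reactants: 8 (2R,3S)-3-[(4Z)-5-iodopent-4-en-1-yl]oxirane-2-carbaldehyde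
Product: 9 (2S,3S)-2-ethynyl-3-[(4Z)-5-iodopent-4-en-1-yl]oxirane
Conditions: dimethyl (1-diazo-2-oxopropyl)phosphonate (1.3 equiv), K2CO3 (2 equiv), MeOH, 0 °C to rt
Reagents that add atoms: dimethyl (1-diazo-2-oxopropyl)phosphonate, COP(=O)(OC)C(=[N+]=[N-])C(C)=O
Why: Seyferth–Gilbert homologation in the Ohira–Bestmann variant, in which the diazomethylphosphonate anion formed by methanolysis adds to the aldehyde and, after Horner–Wadsworth–Emmons-type elimination and 1,2-hydride shift of the alkylidene carbene, gives the terminal alkyne under carbonate conditions too mild to open or epimerise the trans-oxirane.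

**Glycerol core**

Step 8
Reactants: 10 (S)-solketal (1,2-O-isopropylidene-sn-glycerol)
Product: 12 (4S)-4-{[(4-methoxybenzyl)oxy]methyl}-2,2-dimethyl-1,3-dioxolane, via sodium alkoxide of solketal 11 (not isolated)
Conditions: NaH (1.2 equiv), THF/DMF, 0 °C; then 4-methoxybenzyl chloride, n-Bu4NI (5 mol %), rt
Reagents that add atoms: 4-methoxybenzyl chloride, COc1ccc(CCl)cc1
Why: Williamson ether synthesis on the free primary hydroxyl (the future O3), which leaves the stereocentre untouched.

Step 9
Reactants: 12 (4S)-4-{[(4-methoxybenzyl)oxy]methyl}-2,2-dimethyl-1,3-dioxolane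
Product: 13 3-O-(4-methoxybenzyl)-sn-glycerol [(2R)-3-[(4-methoxybenzyl)oxy]propane-1,2-diol]
Conditions: AcOH/H2O (4:1), 40 °C
Reagents that add atoms: none
Why: Acid-catalysed hydrolysis of the isopropylidene acetal frees O1 and O2 while the 4-methoxybenzyl ether survives dilute acetic acid, and no bond at the stereocentre is broken.

Step 10
Reactants: 13 3-O-(4-methoxybenzyl)-sn-glycerol; 14 pent-4-ynoic acid (2.4 equiv)
Product: 15 3-O-(4-methoxybenzyl)-1,2-di-O-(pent-4-ynoyl)-sn-glycerol
Conditions: EDC·HCl (2.6 equiv), DMAP (0.3 equiv), CH2Cl2, 0 °C to rt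
Reagents that add atoms: none
Why: Steglich esterification (carbodiimide activation with acyl transfer by DMAP) acylates both the primary and the secondary hydroxyl with the inexpensive alkynoic acid.

Step 11
Reactants: 15 3-O-(4-methoxybenzyl)-1,2-di-O-(pent-4-ynoyl)-sn-glycerol
Product: 16 1,2-di-O-(5-bromopent-4-ynoyl)-3-O-(4-methoxybenzyl)-sn-glycerol
Conditions: N-bromosuccinimide (2.3 equiv), AgNO3 (20 mol %), acetone, rt, dark
Reagents that add atoms: N-bromosuccinimide, O=C1CCC(=O)N1Br
Why: Silver-catalysed bromination of both terminal alkynes through their silver acetylides should outrun electrophilic bromination of the anisyl ring in acetone, and with esters in place of a free acid no bromolactonisation can occur.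

**Assembly**

Step 12
Reactants: 16 1,2-di-O-(5-bromopent-4-ynoyl)-3-O-(4-methoxybenzyl)-sn-glycerol; 9 (2S,3S)-2-ethynyl-3-[(4Z)-5-iodopent-4-en-1-yl]oxirane (2.4 equiv)
Product: 17 1,2-bis[(8S,9S,13Z)-8,9-epoxy-14-iodotetradec-13-en-4,6-diynoyl]-3-O-(4-methoxybenzyl)-sn-glycerol
Conditions: CuCl (20 mol %), NH2OH·HCl (40 mol %), n-BuNH2 (30% aq.), CH2Cl2, 0 °C, slow addition of 16, dark
Reagents that add atoms: none
Why: Two-fold Cadiot–Chodkiewicz coupling, in which the copper acetylide of 9 (monovalent copper kept reduced by hydroxylamine) displaces bromide from each bromoalkyne to form the C5–C6 bonds of the unsymmetrical diynes, while the alkenyl iodides, the oxiranes and, at 0 °C for a short time in an alcohol-free medium, the esters remain untouched.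

Step 13
Reactants: 17 1,2-bis[(8S,9S,13Z)-8,9-epoxy-14-iodotetradec-13-en-4,6-diynoyl]-3-O-(4-methoxybenzyl)-sn-glycerol
Product: 18 1,2-bis[(8S,9S,13Z)-8,9-epoxy-14-iodotetradec-13-en-4,6-diynoyl]-sn-glycerol
Conditions: DDQ (1.5 equiv), CH2Cl2/pH 7 phosphate buffer (10:1), 0 °C; rapid chromatography on boric-acid-impregnated silica
Reagents that add atoms: none
Why: Oxidative cleavage of the 4-methoxybenzyl ether by DDQ (hydride abstraction to the oxocarbenium ion, hydrolysed by the buffer) runs at neutral pH, which suppresses migration of the O2 acyl group to O3 and leaves alkenyl iodides, diynes and oxiranes intact.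

**Stannane**

Step 14
Reactants: 19 but-1-yne
Product: 21 tributyl(but-1-yn-1-yl)stannane, via but-1-ynyllithium 20 (not isolated)
Conditions: n-BuLi (1.0 equiv), THF, −78 °C; then n-Bu3SnCl, −78 °C to rt
Reagents that add atoms: tributyltin chloride, CCCC[Sn](Cl)(CCCC)CCCC
Why: Deprotonation of the terminal alkyne and trapping of the lithium acetylide with the tin chloride (alkynyl stannylation).

Step 15
Reactants: 21 tributyl(but-1-yn-1-yl)stannane
Product: 23 (Z)-but-1-en-1-yltributylstannane, via 1-stannylbutenylzirconocene chloride 22 (not isolated)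
Conditions: Cp2Zr(H)Cl (1.2 equiv), THF, rt; then H2O
Reagents that add atoms: none
Why: Hydrozirconation adds Zr–H syn across the stannylalkyne with zirconium on the tin-bearing carbon, and protonolysis of the C–Zr bond with retention leaves tin cis to the ethyl group, that is the (Z)-alkenylstannane.

**Key step**

Step 16
Reactants: 18 1,2-bis[(8S,9S,13Z)-8,9-epoxy-14-iodotetradec-13-en-4,6-diynoyl]-sn-glycerol; 23 (Z)-but-1-en-1-yltributylstannane (3 equiv)
Product: 24 1,2-bis[(8S,9S,13Z,15Z)-8,9-epoxyoctadeca-13,15-dien-4,6-diynoyl]-sn-glycerol (target)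
Conditions: Cu(O2C-C4H3S) (copper thiophene-2-carboxylate, 4 equiv), NMP, 0 °C, argon, dark, under 1 h; cold Et2O/brine work-up, rapid chromatography on boric-acid-impregnated silica at 0 °C
Reagents that add atoms: none
Why: The carboxylate on monovalent copper takes the tributyltin group from 23 and generates (Z)-but-1-enylcopper, which inserts into each C14–I bond and then forms the C14–C15 bond by reductive elimination, neither event scrambling alkene geometry. The closest known reaction type is the palladium-free, copper-carboxylate-mediated Stille-type coupling of alkenyl iodides with alkenylstannanes in NMP. No ring closes and no stereocentre is created; the step only has to preserve the two 13Z and two 15Z geometries, which the non-radical copper pathway at 0 °C should secure. The chemoselectivity required is reaction at C–I in preference to SN2 or SN2' opening of the C8–C9 alkynyl oxiranes; a neutral, non-cuprate alkenylcopper without Lewis acid is too weak a nucleophile for that opening, and because no zerovalent palladium is present the propargylic C8–O bonds cannot be ionised to allenylmetal intermediates. The near-neutral medium and short reaction time should also spare the free O3 hydroxyl, the esters and the diynes and limit O2-to-O3 acyl migration.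

**Compound list**

1 | hex-5-yn-1-ol | OCCCCC#C | starting material
2 | 6-iodohex-5-yn-1-ol | OCCCCC#CI | intermediate
3 | (Z)-6-iodohex-5-en-1-ol | OCCCC/C=C\I | intermediate
4 | (Z)-6-iodohex-5-enal | O=CCCC/C=C\I | intermediate
5 | ethyl (2E,7Z)-8-iodoocta-2,7-dienoate | CCOC(=O)/C=C/CCC/C=C\I | intermediate
6 | (2E,7Z)-8-iodoocta-2,7-dien-1-ol | OC/C=C/CCC/C=C\I | intermediate
7 | [(2S,3S)-3-[(4Z)-5-iodopent-4-en-1-yl]oxiran-2-yl]methanol | OC[C@@H]1O[C@H]1CCC/C=C\I | intermediate
8 | (2R,3S)-3-[(4Z)-5-iodopent-4-en-1-yl]oxirane-2-carbaldehyde | O=C[C@@H]1O[C@H]1CCC/C=C\I | intermediate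
9 | (2S,3S)-2-ethynyl-3-[(4Z)-5-iodopent-4-en-1-yl]oxirane | C#C[C@@H]1O[C@H]1CCC/C=C\I | intermediate
10 | (S)-solketal, [(4S)-2,2-dimethyl-1,3-dioxolan-4-yl]methanol | CC1(C)OC[C@H](CO)O1 | starting material
11 | sodium [(4S)-2,2-dimethyl-1,3-dioxolan-4-yl]methanolate | CC1(C)OC[C@H](C[O-])O1.[Na+] | intermediate
12 | (4S)-4-{[(4-methoxybenzyl)oxy]methyl}-2,2-dimethyl-1,3-dioxolane | CC1(C)OC[C@H](COCc2ccc(OC)cc2)O1 | intermediate
13 | 3-O-(4-methoxybenzyl)-sn-glycerol, (2R)-3-[(4-methoxybenzyl)oxy]propane-1,2-diol | OC[C@H](COCc1ccc(OC)cc1)O | intermediate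
14 | pent-4-ynoic acid | C#CCCC(=O)O | starting material
15 | 3-O-(4-methoxybenzyl)-1,2-di-O-(pent-4-ynoyl)-sn-glycerol | C#CCCC(=O)OC[C@H](COCc1ccc(OC)cc1)OC(=O)CCC#C | intermediate
16 | 1,2-di-O-(5-bromopent-4-ynoyl)-3-O-(4-methoxybenzyl)-sn-glycerol | BrC#CCCC(=O)OC[C@H](COCc1ccc(OC)cc1)OC(=O)CCC#CBr | intermediate
17 | 1,2-bis[(8S,9S,13Z)-8,9-epoxy-14-iodotetradec-13-en-4,6-diynoyl]-3-O-(4-methoxybenzyl)-sn-glycerol | I/C=C\CCC[C@@H]1O[C@H]1C#CC#CCCC(=O)OC[C@H](COCc2ccc(OC)cc2)OC(=O)CCC#CC#C[C@@H]1O[C@H]1CCC/C=C\I | intermediate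
18 | 1,2-bis[(8S,9S,13Z)-8,9-epoxy-14-iodotetradec-13-en-4,6-diynoyl]-sn-glycerol | I/C=C\CCC[C@@H]1O[C@H]1C#CC#CCCC(=O)OC[C@H](CO)OC(=O)CCC#CC#C[C@@H]1O[C@H]1CCC/C=C\I | intermediate
19 | but-1-yne | CCC#C | starting material
20 | but-1-ynyllithium | CCC#C[Li] | intermediate
21 | tributyl(but-1-yn-1-yl)stannane | CCC#C[Sn](CCCC)(CCCC)CCCC | intermediate
22 | chloro[(1Z)-1-(tributylstannyl)but-1-en-1-yl]bis(cyclopentadienyl)zirconium | CC/C=C(/[Zr](Cl)(C1C=CC=C1)C1C=CC=C1)\[Sn](CCCC)(CCCC)CCCC | intermediate
23 | (Z)-but-1-en-1-yltributylstannane | CC/C=C\[Sn](CCCC)(CCCC)CCCC | intermediate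
24 | 1,2-bis[(8S,9S,13Z,15Z)-8,9-epoxyoctadeca-13,15-dien-4,6-diynoyl]-sn-glycerol | CC/C=C\C=C/CCC[C@@H]1O[C@H]1C#CC#CCCC(=O)OC[C@H](CO)OC(=O)CCC#CC#C[C@@H]1O[C@H]1CCC/C=C\C=C/CC | target

**Step count and risk**

Total step count: 16. Longest linear sequence: 10 steps (steps 1 to 7, then 12, 13 and 16).

Steps most likely to fail:

Step 16. Oxidative addition of the unactivated alkenyl iodides at copper may be slow, so that only one chain couples while the stannane is lost to homocoupling or protodestannylation. The organocopper may also open an alkynyl oxirane, or the O2 acyl group may migrate to O3 during work-up. The fallback forms the C14–C15 bond early, before oxirane and diyne exist, where zerovalent palladium is harmless. It sets out from 5 and 23: a Stille–Migita coupling (Pd2(dba)3, AsPh3, NMP, rt) should give ethyl (2E,7Z,9Z)-dodeca-2,7,9-trienoate F1. Reduction with i-Bu2AlH gives (2E,7Z,9Z)-dodeca-2,7,9-trien-1-ol F2, and Katsuki–Sharpless epoxidation with L-(+)-diethyl tartrate gives [(2S,3S)-3-[(4Z,6Z)-nona-4,6-dien-1-yl]oxiran-2-yl]methanol F3. TEMPO/PhI(OAc)2 oxidation gives (2R,3S)-3-[(4Z,6Z)-nona-4,6-dien-1-yl]oxirane-2-carbaldehyde F4, and Ohira–Bestmann homologation gives (2S,3S)-2-ethynyl-3-[(4Z,6Z)-nona-4,6-dien-1-yl]oxirane F5. Two-fold Cadiot–Chodkiewicz coupling of F5 with 16 gives 1,2-bis[(8S,9S,13Z,15Z)-8,9-epoxyoctadeca-13,15-dien-4,6-diynoyl]-3-O-(4-methoxybenzyl)-sn-glycerol F6. Brief buffered DDQ treatment at 0 °C then returns to the route at 24, at the price of carrying the diene through six operations.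

Step 12. The second coupling may stall at the mono-diyne, butylamine may aminolyse the glycerol esters, or 9 may be consumed by Glaser homocoupling. The fallback builds the complete acid first and esterifies afterwards. It sets out from 14 and 9: Fischer esterification (MeOH, cat. H2SO4) gives methyl pent-4-ynoate F7, and N-bromosuccinimide/AgNO3 gives methyl 5-bromopent-4-ynoate F8. Single Cadiot–Chodkiewicz coupling of F8 with 9 gives methyl (8S,9S,13Z)-8,9-epoxy-14-iodotetradec-13-en-4,6-diynoate F9. LiOH in THF/H2O at 0 °C gives (8S,9S,13Z)-8,9-epoxy-14-iodotetradec-13-en-4,6-diynoic acid F10. Steglich esterification of F10 (2.4 equiv, EDC·HCl, DMAP) with diol 13 returns to the route at 17.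

Step 13. The O2 acyl group may migrate to O3 during the oxidative debenzylation or on silica, or cleavage may be incomplete on the hindered, lipophilic substrate. The fallback moves the oxidative step to a robust stage and ends with a mild acidic desilylation. It sets out from 16: DDQ in buffered CH2Cl2 gives 1,2-di-O-(5-bromopent-4-ynoyl)-sn-glycerol F11, from which any migrated isomer is removed on boric-acid silica. Et3SiCl/pyridine in CH2Cl2 at −20 °C gives 1,2-di-O-(5-bromopent-4-ynoyl)-3-O-(triethylsilyl)-sn-glycerol F12. Two-fold Cadiot–Chodkiewicz coupling of F12 with 9 gives 1,2-bis[(8S,9S,13Z)-8,9-epoxy-14-iodotetradec-13-en-4,6-diynoyl]-3-O-(triethylsilyl)-sn-glycerol F13. HF·pyridine buffered with pyridine in THF at 0 °C returns to the route at 18.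

Further compounds
F1 | step 16 | ethyl (2E,7Z,9Z)-dodeca-2,7,9-trienoate | CCOC(=O)/C=C/CCC/C=C\C=C/CC
F2 | step 16 | (2E,7Z,9Z)-dodeca-2,7,9-trien-1-ol | OC/C=C/CCC/C=C\C=C/CC
F3 | step 16 | [(2S,3S)-3-[(4Z,6Z)-nona-4,6-dien-1-yl]oxiran-2-yl]methanol | OC[C@@H]1O[C@H]1CCC/C=C\C=C/CC
F4 | step 16 | (2R,3S)-3-[(4Z,6Z)-nona-4,6-dien-1-yl]oxirane-2-carbaldehyde | O=C[C@@H]1O[C@H]1CCC/C=C\C=C/CC
F5 | step 16 | (2S,3S)-2-ethynyl-3-[(4Z,6Z)-nona-4,6-dien-1-yl]oxirane | C#C[C@@H]1O[C@H]1CCC/C=C\C=C/CC
F6 | step 16 | 1,2-bis[(8S,9S,13Z,15Z)-8,9-epoxyoctadeca-13,15-dien-4,6-diynoyl]-3-O-(4-methoxybenzyl)-sn-glycerol | CC/C=C\C=C/CCC[C@@H]1O[C@H]1C#CC#CCCC(=O)OC[C@H](COCc2ccc(OC)cc2)OC(=O)CCC#CC#C[C@@H]1O[C@H]1CCC/C=C\C=C/CC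
F7 | step 12 | methyl pent-4-ynoate | C#CCCC(=O)OC
F8 | step 12 | methyl 5-bromopent-4-ynoate | BrC#CCCC(=O)OC
F9 | step 12 | methyl (8S,9S,13Z)-8,9-epoxy-14-iodotetradec-13-en-4,6-diynoate | COC(=O)CCC#CC#C[C@@H]1O[C@H]1CCC/C=C\I
F10 | step 12 | (8S,9S,13Z)-8,9-epoxy-14-iodotetradec-13-en-4,6-diynoic acid | OC(=O)CCC#CC#C[C@@H]1O[C@H]1CCC/C=C\I
F11 | step 13 | 1,2-di-O-(5-bromopent-4-ynoyl)-sn-glycerol | BrC#CCCC(=O)OC[C@H](CO)OC(=O)CCC#CBr
F12 | step 13 | 1,2-di-O-(5-bromopent-4-ynoyl)-3-O-(triethylsilyl)-sn-glycerol | BrC#CCCC(=O)OC[C@H](CO[Si](CC)(CC)CC)OC(=O)CCC#CBr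
F13 | step 13 | 1,2-bis[(8S,9S,13Z)-8,9-epoxy-14-iodotetradec-13-en-4,6-diynoyl]-3-O-(triethylsilyl)-sn-glycerol | I/C=C\CCC[C@@H]1O[C@H]1C#CC#CCCC(=O)OC[C@H](CO[Si](CC)(CC)CC)OC(=O)CCC#CC#C[C@@H]1O[C@H]1CCC/C=C\I
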